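The east run ended with more of its consumed left-handed substrate in left-handed product than the south-east run, a share of 0.396 against 0.210, as read at each run's last reading.

common to all: left-handed substrate 0.10 M; right-handed substrate 0.10 M
- south-east: coupling partner 0.15 M; temperature 40 °C; run made earlier
- east: coupling partner 0.60 M; temperature 52 °C; run made earlier
- Wednesday's: coupling partner 0.300 M; temperature 60 °C; time 15 h
- Friday's: coupling partner 0.300 M; temperature 45 °C; time 15 h

| run | time / h | left-handed product / % | left-handed substrate / % |
|---|---|---|---|
| south-east | 4.00 | 4.2 | 40.6 |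
| south-east | 5.00 | 5.4 | 36.8 |
| south-east | 8.00 | 6.2 | 29.9 |
| south-east | 15.0 | 6.1 | 19.5 |
| south-east | 20.0 | 8.2 | 16.3 |
| south-east | 30.0 | 9.6 | 11.2 |
| south-east | 60.0 | 9.9 | 2.9 |
| east | 2.50 | 14.7 | 19.5 |
| east | 5.00 | 17.4 | 8.9 |
| east | 8.00 | 19.2 | 4.8 |
| east | 10.0 | 18.2 | 3.9 |
| east | 12.0 | 18.7 | 1.0 |
| east | 15.0 | 18.9 | 1.4 |
| east | 20.0 | 19.8 | 0 |

(standard deviation of a reading: 1 percentage point)

- coupling partner is single-handed; left-handed substrate and right-handed substrate are mirror images of each other, charged as a racemate, each of them at the stated concentration
- the handed part of coupling partner does not stay in what it makes, so the products of the two hands are mirror images too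

- which flask leads in amount of left-handed product, in percent of the left-handed substrate and right-handed substrate together charged ("all alike" within 1.5 percentage points) (Wednesday's / Friday's / all alike)
- how much left-handed product is there at the end, in percent of the left-handed substrate and right-handed substrate together charged: Wednesday's
- how much left-handed product is there at the end, in percent of the left-handed substrate and right-handed substrate together charged: Friday's

Left-handed substrate starts at 0.5 of the charge and either couples or is lost some other way. Dividing one rate by the other removes time, so take share/(1 − share). The runs give 0.266 at 1.50 equivalents of coupling partner and 0.656 at 6.00, which is a power of 0.650. I assume temperature plays no part, which these runs cannot test. At 3.00 equivalents, the capture ratio, counting left-handed product made per left-handed substrate lost otherwise, is 0.418. Both flasks therefore end at 14.7 % if they finish.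

Is one number enough? Left-handed substrate reached 19.5 % after 15.0 h in the south-east run and after 2.50 h in the east run. Spreading that factor evenly over the degrees, with the partner change riding along, gives first-order exponents of 18.7 for Wednesday's and 1.99 for Friday's. Friday's has then consumed 0.863, so it reaches 12.7 % against 14.7 % for Wednesday's. The gap is 2 percentage points and the margin 1.5 points, so my reckoning puts Wednesday's first.

The forecast put Friday's first, with 8.5 % for Wednesday's and 15.5 % for Friday's, holding that “The loss pathway is far more temperature-sensitive”.

The flasks give 13.1 % for Wednesday's and 12.8 % for Friday's, so the verdict is all alike.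

    achiral form → side product (k = 0.0190 min⁻¹, Ea = 99.0 kJ mol⁻¹)
    achiral form → waste (k = 0.0120 min⁻¹, Ea = 111 kJ mol⁻¹)
    left-handed substrate ⇌ achiral form (K = 1.30, k = 0.0120 min⁻¹, Ea = 111 kJ mol⁻¹, ΔH = −18.0 kJ mol⁻¹)
    coupling partner + right-handed substrate → right-handed product (k = 0.0100 M⁻¹ min⁻¹, Ea = 91.0 kJ mol⁻¹)
    left-handed product ⇌ right-handed product (k = 0.00790 min⁻¹, Ea = 113 kJ mol⁻¹)
    coupling partner + left-handed substrate → left-handed product (k = 0.0170 M⁻¹ min⁻¹, Ea = 88.0 kJ mol⁻¹)
    2 coupling partner → self-condensation product (k = 0.00720 M⁻¹ min⁻¹, Ea = 67.0 kJ mol⁻¹)
    right-handed substrate ⇌ achiral form (K = 1.30, k = 0.0120 min⁻¹, Ea = 111 kJ mol⁻¹, ΔH = −18.0 kJ mol⁻¹)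
    (constants at 60 °C)

A neighbour of Wednesday's holds 0.075 M of coupling partner, or 0.750 equiv. Its capture ratio scales from 0.418 to 0.170, so it should end at 7.25 % once finished. It does finish, with 0.12 % of its left-handed substrate left. Its left-handed product stands lower than reckoned, at 4.70 %, beside 35.0 % of waste and 55.4 % of side product.

The runs are calculated for an exercise; noise was put on by code.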